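## Retrosynthetic overview

1. Target 9 ⇒ two molecules of (12E)-labda-8(17),12,14-trien-18-ol 8 by an endo, "ortho" Diels–Alder dimerisation (bonds C14–C12′ and C15–C15′). The central cyclohexene (ring C) is the only ring built and is formed last.
2. 8 ⇒ aldehyde 6 by two Wittig olefinations (C12=C13 with E geometry, then C14=C15).
3. 6 ⇒ 18-hydroxysclareolide 2 by lactone aminolysis, regioselective dehydration to the 8(17)-alkene and reduction. Rings A and B with C5, C9 and C10 are bought in (+)-sclareolide 1.
4. Key disconnection: the C18–O bond. 2 ⇒ 1 by hydroxylation of the equatorial 4α-methyl, which makes the C–O bond and creates the C4 stereocentre in the first step.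

Assumption: labdane numbering is used (C18 = 4α carbon, C19 = 4β-methyl, C20 = methyl on C10, C17 = carbon on C8). In 9, unit A is the half that keeps the 12E alkene and unit B (primed locants) is the half whose diene became ring C.

## Route

Step 1
Reactants: 1 (+)-sclareolide
Product: 2 18-hydroxysclareolide (4α-hydroxymethyl and 4β-methyl; 4R)
Conditions: cytochrome P450 BM3 (CYP102A1) variant evolved for C18 selectivity (0.2 mol%), NADP+ (cat.), glucose, glucose dehydrogenase, air, KH2PO4/K2HPO4 buffer pH 8.0, 2% EtOH, 25 °C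
Reagents that add atoms: dioxygen, O=O
Why: Proposed new method: a P450 BM3 variant that hydroxylates the equatorial 4α-methyl of sclareolide, in which the ferryl-oxo haem (iron in its tetravalent state, porphyrin radical cation) abstracts a C18 hydrogen and oxygen rebound forms the C18–O bond, so site selection comes from substrate positioning and not from C–H bond strength; the design keeps the lactone carbonyl anchored at the channel mouth (R47/Y51) and narrows the pocket above the haem (bulky residues at positions 78, 82, 87 and 328) so that only the tip of ring A reaches the oxidant, where the equatorial C18 methyl projects furthest while the axial C19 methyl is screened by the syn-axial C20 methyl and the weaker C2/C3 C–H bonds are held back, which selects one of two diastereotopic methyl groups and so sets C4 as 4R; the closest known reaction types are the engineered P450 BM3 3β-hydroxylation of sclareolide, terminal-methyl hydroxylation by ω-hydroxylases and the C18/C19/C23 methyl oxidations of terpenoid-tailoring P450 enzymes.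

Step 2
Reactants: 2 18-hydroxysclareolide
Product: 3 8α,18-dihydroxy-13,14,15,16-tetranorlabdan-12-oic acid N-methoxy-N-methylamide
Conditions: MeNH(OMe)·HCl (4 equiv), Me3Al (4 equiv), CH2Cl2, 0 °C to rt; aq. KNaC4H4O6 (tartrate) work-up; crude product used at once
Reagents that add atoms: N,O-dimethylhydroxylamine hydrochloride, CNOC.Cl
Why: Aluminium-amide aminolysis of the lactone (Weinreb amide formation) cleaves the acyl C–O bond, so C8 keeps its configuration and the free hydroxyl only consumes one more equivalent of Me3Al.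

Step 3
Reactants: 3 8α,18-dihydroxy-13,14,15,16-tetranorlabdan-12-oic acid N-methoxy-N-methylamide
Product: 5 18-acetoxy-13,14,15,16-tetranorlabd-8(17)-en-12-oic acid N-methoxy-N-methylamide, via hydroxy acetate 4 (not isolated)
Conditions: Ac2O (1.2 equiv), pyridine, CH2Cl2, 0 °C to rt; then SOCl2 (3 equiv), −78 °C; aq. NaHCO3
Reagents that add atoms: acetic anhydride, CC(=O)OC(C)=O
Why: Ac2O/pyridine acetylates only the primary hydroxyl, and the SOCl2/pyridine dehydration then runs as an E2 elimination through the equatorial 8α-chlorosulfite, which has no anti-periplanar ring hydrogen and therefore loses a C17 hydrogen to give the exocyclic 8(17)-alkene.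

Step 4
Reactants: 5 18-acetoxy-13,14,15,16-tetranorlabd-8(17)-en-12-oic acid N-methoxy-N-methylamide
Product: 6 18-hydroxy-13,14,15,16-tetranorlabd-8(17)-en-12-al
Conditions: i-Bu2AlH (4.5 equiv), THF, −78 to −40 °C; aq. KNaC4H4O6 (tartrate)
Reagents that add atoms: none
Why: Weinreb amide reduction stops at the chelated tetrahedral aluminate, which gives the aldehyde only on work-up, while the same hydride cleaves the acetate reductively, so the protecting group is removed without an extra step and no stereocentre is touched.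

Step 5
Reactants: 6 18-hydroxy-13,14,15,16-tetranorlabd-8(17)-en-12-al
Product: 7 (12E)-18-hydroxy-15-norlabda-8(17),12-dien-14-al
Conditions: Ph3P=C(CH3)CHO (1.5 equiv), toluene, 90 °C
Reagents that add atoms: 2-(triphenylphosphoranylidene)propanal, CC(C=O)=P(c1ccccc1)(c1ccccc1)c1ccccc1
Why: Wittig olefination with a carbonyl-stabilised ylide gives the (E)-2-methyl enal (C11 trans to CHO, typically above 95:5), which fixes the 12E geometry.

Step 6
Reactants: 7 (12E)-18-hydroxy-15-norlabda-8(17),12-dien-14-al
Product: 8 (12E)-labda-8(17),12,14-trien-18-ol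
Conditions: Ph3PCH3Br (3.2 equiv), KOt-Bu (3.0 equiv), THF, 0 °C to rt
Reagents that add atoms: methyltriphenylphosphonium bromide, C[P+](c1ccccc1)(c1ccccc1)c1ccccc1.[Br-]
Why: Wittig methylenation by the non-stabilised ylide adds 1,2 to the enal carbonyl (excess ylide covers the free hydroxyl) and completes the 12E,14-diene without touching the trisubstituted alkene.

Step 7
Reactants: 8 (12E)-labda-8(17),12,14-trien-18-ol (two molecules)
Product: 9 CNP0194625.1, the cis (14S,12′S) Diels–Alder dimer of 8
Conditions: neat under argon, BHT (1 mol%), 130 °C, sealed tube, 48–72 h; silica gel, then preparative HPLC; unreacted 8 recycled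
Reagents that add atoms: none
Why: Thermal Diels–Alder dimerisation in which the s-cis 12′E,14′-diene of one molecule adds to the unhindered C14=C15 vinyl group of a second; joining the two unsubstituted CH2 termini (C15–C15′) gives the "ortho" regiochemistry, and the endo transition state puts the C14 substituent cis to the outward C11′ chain on C12′, but the decalin stereocentres are too remote to bias the diene face, so the 14S,12′S target is expected in about equal amount with its 14R,12′R cis diastereomer and is separated from it by HPLC.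

## Compound list

1 | (+)-sclareolide (13,14,15,16-tetranorlabdano-12,8α-lactone; 3aR,5aS,9aS,9bR) | C[C@@]12CC[C@H]3C(C)(C)CCC[C@]3(C)[C@H]1CC(=O)O2 | starting material
2 | 18-hydroxysclareolide (4α-CH2OH, 4β-CH3; 4R) | C[C@@]12CC[C@H]3[C@](C)(CO)CCC[C@]3(C)[C@H]1CC(=O)O2 | intermediate
3 | 8α,18-dihydroxy-13,14,15,16-tetranorlabdan-12-oic acid N-methoxy-N-methylamide | C[C@@]1(O)CC[C@H]2[C@](C)(CO)CCC[C@]2(C)[C@H]1CC(=O)N(C)OC | intermediate
4 | 18-acetoxy-8α-hydroxy-13,14,15,16-tetranorlabdan-12-oic acid N-methoxy-N-methylamide | C[C@@]1(O)CC[C@H]2[C@](C)(COC(C)=O)CCC[C@]2(C)[C@H]1CC(=O)N(C)OC | intermediate (not isolated)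
5 | 18-acetoxy-13,14,15,16-tetranorlabd-8(17)-en-12-oic acid N-methoxy-N-methylamide | C=C1CC[C@H]2[C@](C)(COC(C)=O)CCC[C@]2(C)[C@H]1CC(=O)N(C)OC | intermediate
6 | 18-hydroxy-13,14,15,16-tetranorlabd-8(17)-en-12-al | C=C1CC[C@H]2[C@](C)(CO)CCC[C@]2(C)[C@H]1CC=O | intermediate
7 | (12E)-18-hydroxy-15-norlabda-8(17),12-dien-14-al | C=C1CC[C@H]2[C@](C)(CO)CCC[C@]2(C)[C@H]1C/C=C(\C)C=O | intermediate
8 | (12E)-labda-8(17),12,14-trien-18-ol | C=C1CC[C@H]2[C@](C)(CO)CCC[C@]2(C)[C@H]1C/C=C(\C)C=C | intermediate
9 | CNP0194625.1: unit A (labda-8(17),12E-dien-18-ol, bonded at C14) and unit B (labd-8(17)-en-18-ol, bonded through C11′ to C12′) on a 3-methylcyclohex-3-ene ring C14–C15–C15′–C14′=C13′(CH3)–C12′, with C14 and C12′ substituents cis (14S,12′S) | C=C1CC[C@H]2[C@](C)(CO)CCC[C@]2(C)[C@H]1C/C=C(\C)[C@H]1CCC=C(C)[C@H]1C[C@H]1C(=C)CC[C@H]2[C@](C)(CO)CCC[C@]12C | target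

## Step count and risks

Total steps: 7. Longest linear sequence: 7 (1 → 9).

Steps most likely to fail:

**Step 1 (the proposed enzymatic C18 hydroxylation).** The variant may still prefer the weaker C3/C2 C–H bonds or over-oxidise C18 to the aldehyde or acid. Fallback with known chemistry, setting out from 1 and coming back at 2: a known 3β-selective P450 BM3 variant converts 1 into 3β-hydroxysclareolide F1. Et2SiH2 with [Ir(cod)OMe]2 (cat.) gives the diethyl(hydrido)silyl ether F2. Hydroxyl-directed γ-C–H silylation ([Ir(cod)OMe]2, 3,4,7,8-tetramethyl-1,10-phenanthroline, norbornene, THF, 120 °C) occurs at the equatorial 4α-methyl and gives the oxasilolane F3. Tamao–Fleming oxidation (H2O2, KHCO3, THF/MeOH) gives the 3β,18-diol F4. Thiocarbonyldiimidazole closes the cyclic thionocarbonate F5. Bu3SnH/AIBN in toluene then cleaves the secondary C3–O bond selectively (secondary over primary radical), and hydrolysis of the remaining thiocarbonate residue (K2CO3, MeOH; dilute acid work-up to reclose any opened lactone) returns 2.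

**Step 3 (telescoped acetylation and dehydration).** Acetic acid in the pot may open an ionising pathway that lowers the exo selectivity or lets the γ-hydroxy amide relactonise, and the acetate must then come off cleanly in step 4. Fallback, setting out from 3 and coming back at 6: change to a persistent silyl ether with each operation isolated. TBSCl/imidazole/DMF silylates only the primary hydroxyl and gives the silyl ether F6. SOCl2/pyridine/CH2Cl2 at −78 °C gives the exocyclic alkene F7, with endocyclic isomers removed on AgNO3-impregnated silica. i-Bu2AlH (1.5 equiv, −78 °C) gives the silyloxy aldehyde F8, and Bu4NF in THF returns 6.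

**Step 7 (thermal dimerisation).** Neither the cis/trans ratio nor the facial pairing is controlled, so the target is expected as only about a fifth to a quarter of the dimer fraction and may be hard to separate; oligomerisation is also possible. Fallback, setting out from 8 (with 6 from the main line) and coming back at 9: build ring C by a catalyst-controlled cross Diels–Alder reaction and attach unit A afterwards.
- Ring C: 8 and acrolein under iminium catalysis ((5R)-5-benzyl-2,2,3-trimethylimidazolidin-4-one hydrochloride, 20 mol%, CH3CN/H2O 95:5, rt; the enantiomeric catalyst if the opposite ring sense is found) give the endo, "ortho" cis-cyclohexenecarbaldehyde F9, so the catalyst and not the remote decalin fixes C14 and C12′. The "ortho" outcome relies on the 1-alkyl substituent of the diene outweighing the 2-methyl group and is the main uncertainty here.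
- Alkenyl partner: Colvin homologation (Me3SiC(Li)N2, THF, −78 to 0 °C, non-epimerising) gives the alkyne F10. Zirconium-catalysed methylalumination (Me3Al, Cp2ZrCl2 cat., CH2Cl2) followed by I2 gives the (E)-iodoalkene F11.
- Alkyl partner: 6 is acetylated (Ac2O, pyridine) to the acetoxy aldehyde F12, oxidised (NaClO2, NaH2PO4, 2-methyl-2-butene) to the acid F13 and coupled with N-hydroxyphthalimide (N,N′-diisopropylcarbodiimide) to the N-hydroxyphthalimide ester F14.
- Union: nickel-catalysed reductive decarboxylative alkenylation of F14 with F11 (NiBr2(dme), 4,4′-di-tert-butyl-2,2′-bipyridine, Zn, DMA) forms the C11–C12 bond with retention of the E geometry and gives the monoacetate F15. K2CO3/MeOH then gives 9.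

## Further compounds

F1 | step 1 | 3β-hydroxysclareolide | C[C@@]12CC[C@H]3C(C)(C)[C@@H](O)CC[C@]3(C)[C@H]1CC(=O)O2
F2 | step 1 | 3β-(diethylsilyloxy)sclareolide (diethyl(hydrido)silyl ether of F1) | C[C@@]12CC[C@H]3C(C)(C)[C@@H](O[SiH](CC)CC)CC[C@]3(C)[C@H]1CC(=O)O2
F3 | step 1 | oxasilolane of sclareolide (3β-O–SiEt2–C18 bridge) | C[C@@]12CC[C@H]3[C@]4(C)C[Si](CC)(CC)O[C@H]4CC[C@]3(C)[C@H]1CC(=O)O2
F4 | step 1 | 3β,18-dihydroxysclareolide | C[C@@]12CC[C@H]3[C@](C)(CO)[C@@H](O)CC[C@]3(C)[C@H]1CC(=O)O2
F5 | step 1 | 3β,18-O-thiocarbonyl derivative of F4 (cyclic thionocarbonate) | C[C@@]12CC[C@H]3[C@]4(C)COC(=S)O[C@H]4CC[C@]3(C)[C@H]1CC(=O)O2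
F6 | step 3 | 18-(tert-butyldimethylsilyloxy)-8α-hydroxy-13,14,15,16-tetranorlabdan-12-oic acid N-methoxy-N-methylamide | C[C@@]1(O)CC[C@H]2[C@](C)(CO[Si](C)(C)C(C)(C)C)CCC[C@]2(C)[C@H]1CC(=O)N(C)OC
F7 | step 3 | 18-(tert-butyldimethylsilyloxy)-13,14,15,16-tetranorlabd-8(17)-en-12-oic acid N-methoxy-N-methylamide | C=C1CC[C@H]2[C@](C)(CO[Si](C)(C)C(C)(C)C)CCC[C@]2(C)[C@H]1CC(=O)N(C)OC
F8 | step 3 | 18-(tert-butyldimethylsilyloxy)-13,14,15,16-tetranorlabd-8(17)-en-12-al | C=C1CC[C@H]2[C@](C)(CO[Si](C)(C)C(C)(C)C)CCC[C@]2(C)[C@H]1CC=O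
F9 | step 7 | cis-cyclohexenecarbaldehyde (acrolein adduct of 8; CHO on C14, unit B on C12′) | O=C[C@H]1CCC=C(C)[C@H]1C[C@H]1C(=C)CC[C@H]2[C@](C)(CO)CCC[C@]12C
F10 | step 7 | cis-ethynylcyclohexene (alkyne from F9) | C#C[C@H]1CCC=C(C)[C@H]1C[C@H]1C(=C)CC[C@H]2[C@](C)(CO)CCC[C@]12C
F11 | step 7 | (E)-iodoalkene (E)-CHI=C(CH3)– on C14 | I/C=C(\C)[C@H]1CCC=C(C)[C@H]1C[C@H]1C(=C)CC[C@H]2[C@](C)(CO)CCC[C@]12C
F12 | step 7 | 18-acetoxy-13,14,15,16-tetranorlabd-8(17)-en-12-al | C=C1CC[C@H]2[C@](C)(COC(C)=O)CCC[C@]2(C)[C@H]1CC=O
F13 | step 7 | 18-acetoxy-13,14,15,16-tetranorlabd-8(17)-en-12-oic acid | C=C1CC[C@H]2[C@](C)(COC(C)=O)CCC[C@]2(C)[C@H]1CC(=O)O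
F14 | step 7 | N-hydroxyphthalimide ester of F13 | C=C1CC[C@H]2[C@](C)(COC(C)=O)CCC[C@]2(C)[C@H]1CC(=O)ON1C(=O)c2ccccc2C1=O
F15 | step 7 | 18-O-acetate (unit A) of 9 | C=C1CC[C@H]2[C@](C)(COC(C)=O)CCC[C@]2(C)[C@H]1C/C=C(\C)[C@H]1CCC=C(C)[C@H]1C[C@H]1C(=C)CC[C@H]2[C@](C)(CO)CCC[C@]12C
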